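## The problem

Target 23 (C30H32O4) is the C2-symmetric head-to-head dimer of two identical lindenane lactone units. Lindenane numbering (C1–C15, primed in the second half) is used throughout, and β means the face of ring B that carries the angular methyl C14. In each half a cyclopropane (C1–C2–C3) is cis-fused to cyclopentane ring A (C1, C3, C4, C5, C10), ring A is trans-fused to cyclohexane ring B (C5–C10), and ring B carries an α-methylbutenolide (C7=C11, C12 carbonyl, ring oxygen on C8); the halves are joined by a cyclobutane C8–C9–C9'–C8'. There are twelve stereocentres, six per half (C1, C3, C5, C8, C9, C10): the cyclopropane CH2 and C14 are β, H-1, H-3 and H-5 are α, and the two cyclobutane bonds at C8 and C9 are α with the lactone oxygen β. The cyclopropane makes ring A a rigid bowl with an open α face, so C1/C3 can dictate C10, and C10 with the cyclopropane can dictate C5–H and the face on which C8=C9 dimerises; only C1/C3 need absolute control. The hard relationship is at C5, where C6 must sit on the more hindered β face, an arrangement that is thermodynamically fragile while C4 is a ketone. The groups that will not survive rough treatment are the vinylcyclopropane (C4=C15 beside C3; acid, hydrogenolysis), the γ-alkylidene butenolide of the monomer (base, nucleophiles, light) and the cyclobutane flanked by two lactone carbons. The key step is possible because in ring A the cyclopropane carbon C3 is α and C1 is β to C4, with C2 bridging them: this is the pattern left when hydride adds to the β-carbon of a 3-(halomethyl)cyclopent-2-enone and the enolate carbon is alkylated by the halomethyl group.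

## Retrosynthesis

The cyclobutane is cut first: C8–C8' and C9–C9' are broken to give two molecules of monomer 22. Compared with a stepwise ionic joining, this removes four stereocentres and the symmetry problem in one operation and leaves a C15 compound. The forward [2+2] reaction must be head-to-head, anti, and on the α face of each alkene; the axial C14 methyl next to C9 and the stability of a C8,C8' diradical should favour this.

In 22 the butenolide is removed by cutting C7–C11 and O–C12, through aldol 21, back to ketone 19 and keto ester 20. This places the ring B oxygen at C8, where the ketone directs both bond formations (enolate at C7, enol oxygen at C8). A lactone built on a C7 carbonyl would need a separate oxidation at C8. The forward reaction must enolise 19 towards C7, which the quaternary C10 next to C9 ensures.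

The exocyclic alkene C4=C15 of 19 is cut to a C4 ketone, with C8 kept at the alcohol level (18, then 17) so that two carbonyls never compete. Precursor 17 has one carbon fewer and only robust functions. The forward methylenation must leave the epimerisable C5 untouched, which rules out basic ylides.

C5–H and C6–H of 17 are cut to enone 16 (C5=C6). The neighbouring cut, C5–C6 by enolate alkylation of a ring A ketone, is rejected: electrophiles reach such bicyclic enolates from the exo (α) face and would place C6 cis to C9. Making the C–H bond last lets the open α face work for the trans fusion. The forward hydrogenation must be a syn addition to the α face; the 8α-hydroxyl of 16 is placed to deliver the catalyst there.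

Ring B of 16 is opened at C5=C6 (ring-closing metathesis of 14, with silyl ether 15 in between), the exocyclic methylene of 14 is removed (13), the silyl group taken off (12) and C7–C8 cut to aldehyde 11. This puts oxygen on C8 from the start; a shorter diallyl/metathesis closure would leave a C7=C8 alkene that cannot be oxidised regioselectively. The forward steps need aldehyde-over-ketone selectivity, a defined carbinol configuration by catalyst control, and protection of the alcohol against conjugate addition to the α-methylene ketone.

Aldehyde 11 comes from allyl ketone 10, and C9–C10 of 10 is cut to β-methyl enone 8. The quaternary centre is made by conjugate addition, so the incoming carbon (C9) takes the α face and C14 ends up β; introducing the two carbons in the reverse order would give the wrong C10.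

The methyl group (C10–C14) and the two ring unsaturations are removed stepwise, 8 to 6 to saturated ketone 4. Only standard enone chemistry is needed, and the transient stereocentre of the first addition is erased.

Finally the cyclopropane of 4 is opened at C2–C3 with removal of the hydride at C1, giving achiral bromo enone 3, made from 1 and 2. This cut carries the plan: a bicycle with two stereocentres is traded for a flat enone, and the forward reaction must choose one enantioface of 3 and cyclise instead of protonating.

## Roads not taken

Alternative 1: Both rings A and both cyclopropanes are cut at once (C1–C3 and C2–C3 in each half), leading back to a bis(α-diazoketone) A2 on a preformed 6-4-6 bis-butenolide core. Forward, Rh2(OAc)4 (divalent rhodium) would decompose both diazo groups and each carbene would add to the neighbouring vinyl group to give diketone A1, followed by a twofold methylenation.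
- Merits: it is two-directional, uses the C2 symmetry, and solves the cyclobutane early on simple material.
- Weak points: the core must be dimerised from a monomer without ring A, so face and head-to-head selectivity rest only on the small difference between methyl and vinyl at C10. The quaternary C10 and the trans C5 acyl group need their own enantiocontrol. Two carbenoids beside enol lactones invite C–H insertion and ylide formation. Each carbene must add to the vinyl face that puts C2 syn to C14. Two hindered, epimerisable ketones must be methylenated at the end.
- Comparison: if the core dimerisation were selective, this road would be shorter than the 16 steps chosen here and would avoid photochemistry on an advanced monomer. The chosen plan sets against it one catalytic step for absolute configuration, relay of every other centre from the cyclopropane, and dimerisation of a monomer whose β face is doubly shielded.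

Alternative 2: Ring A is cut into three components (C4–C5, C3–C4 and C1–C10). Forward, pent-1-en-4-yne A4 is complexed with Co2(CO)8 (zerovalent cobalt) and combined with cyclopropene A5 and CO in a Pauson–Khand reaction to give A3, the cyclopropane-fused cyclopentenone already carrying the C5 allyl group.
- Merits: one step builds what takes four steps here (up to 8), the strained alkene is a good partner, and the alkyne substituent ends up next to the carbonyl as required.
- Weak points: A5 is an unstable gas that must be made and used cold. A3 is racemic unless a chiral ligand or auxiliary is added, because nothing in the components is chiral. C10 of A3 carries hydrogen, so the quaternary centre needs two conjugate additions with an oxidation in between, the second onto a tetrasubstituted enone. C5 would still have to be set by protonation.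
- Comparison: this road is more convergent and reaches a C5-substituted ring A faster. The chosen plan sets against it secured absolute configuration at C1/C3 and construction of C10 on an unhindered trisubstituted enone.

Alternative 3: The cyclopropane is cut at C1–C2 and C2–C3, leading back to a trans-hydrindenol A7 of the kind available from enantioselective Robinson annulation chemistry. Forward, Et2Zn and CH2I2 form a zinc carbenoid that binds the 4β-hydroxyl and adds CH2 to the same face, giving A6.
- Merits: hydroxyl-directed cyclopropanation is among the most reliable reactions available, and the ring fusion and C10 come from classical chemistry.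
- Weak points: the ring B oxygen of A6 sits at C7, so the butenolide needs an extra oxidation at C8 or a carbonyl transposition. The allylic alcohol of A7 requires a 1,3-transposition in ring A. The trans fusion of such hydrindanes itself costs several steps.
- Comparison: in stereochemical reliability at C5, C10 and the cyclopropane this road is at least as safe as the chosen one, and safer for the ring fusion, which here depends on step 11. The chosen plan sets against it a two-step entry to enantiopure ring A, oxygen placed directly at C8, and no transpositions.

Key step: step 2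

Assumption: an Old Yellow Enzyme-family variant that accepts ring enone 3 and delivers hydride to the face leading to (1S,5R)-4 can be found by screening homologues; the reaction type is known for open-chain β-(halomethyl) enals and enones.

## Route

Step 1
Reactants: 1 3-methylcyclopent-2-en-1-one; 2 N-bromosuccinimide
Product: 3 3-(bromomethyl)cyclopent-2-en-1-one
Conditions: AIBN (cat.), PhCF3, 85 °C
Reagents that add atoms: none
Why: Wohl–Ziegler bromination; a bromine atom abstracts a γ-hydrogen to give a delocalised radical that is brominated at the exocyclic terminus, and the ring-brominated isomer expected as a minor product is removed by chromatography.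

Step 2
Reactants: 3 3-(bromomethyl)cyclopent-2-en-1-one
Product: 4 (1S,5R)-bicyclo[3.1.0]hexan-2-one
Conditions: ene-reductase variant (Old Yellow Enzyme family, proton-donor Tyr→Phe), NADP+ (cat.), D-glucose, glucose dehydrogenase, potassium phosphate buffer pH 7.0, 5% DMSO, 30 °C
Reagents that add atoms: none
Why: Reduced flavin (FMNH2, regenerated through NADPH) transfers hydride to the β-carbon of the enone, held by hydrogen bonds to its carbonyl oxygen; this carbon becomes C5 of 4 (lindenane C1). With the tyrosine that normally protonates the α-carbon replaced by phenylalanine, the bound enolate lives long enough for its α-carbon (C1 of 4, lindenane C3) to displace bromide from the neighbouring CH2Br (lindenane C2) in a 3-exo-tet SN2 closure that forms the cyclopropane. The closest known reaction type is the ene-reductase reductive carbocyclisation of open-chain β-(halomethyl) enals and enones; here the same bond is formed on a ring enone, whose parent 3-alkylcyclopentenones are ordinary substrates of these enzymes. C5 is set by the face from which the flavin delivers hydride, that is by the binding orientation of 3 in the active site. C1 follows because the bromomethyl group is pushed to the opposite face and only a cis-fused bicycle can close. The step needs C=C over C=O reduction (intrinsic to flavin ene-reductases), cyclisation over protonation (secured by the Tyr→Phe exchange and the good leaving group) and the (1S,5R) sense (to be found among homologues with opposite binding modes). A small chemical hydride would attack the carbonyl or the allylic bromide and could not distinguish the enantiofaces of this achiral enone.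

Step 3
Reactants: 4 (1S,5R)-bicyclo[3.1.0]hexan-2-one
Product: 6 (1S,5S)-bicyclo[3.1.0]hex-3-en-2-one, via silyl enol ether 5 (not isolated)
Conditions: LiN(iPr)2, Me3SiCl, THF, −78 °C; solvent exchange; Pd(OAc)2 (1.05 equiv), MeCN, rt
Reagents that add atoms: chlorotrimethylsilane, C[Si](C)(C)Cl (silicon is carried by 5 only)
Why: Deprotonation can occur only at C3, because the bridgehead α-hydrogen is a cyclopropyl C–H whose enolate would be a bridgehead alkene; Saegusa–Ito oxidation (palladium enolate, β-hydride elimination) then gives the enone without touching the cyclopropane.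

Step 4
Reactants: 6 (1S,5S)-bicyclo[3.1.0]hex-3-en-2-one
Product: 8 (1S,5R)-4-methylbicyclo[3.1.0]hex-3-en-2-one, via silyl enol ether 7 (not isolated)
Conditions: MeMgBr, CuBr·SMe2 (5 mol %), Me3SiCl, THF, −78 °C; solvent exchange; Pd(OAc)2 (1.05 equiv), MeCN, rt
Reagents that add atoms: methylmagnesium bromide, C[Mg]Br; chlorotrimethylsilane, C[Si](C)(C)Cl (silicon is carried by 7 only)
Why: Copper-catalysed conjugate addition with silyl trapping puts methyl on the β-carbon from the convex face, anti to the cyclopropane, and a second Saegusa–Ito oxidation erases that stereocentre and leaves the β-methyl enone. The methyl group must be in place before the second carbon substituent arrives.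

Step 5
Reactants: 8 (1S,5R)-4-methylbicyclo[3.1.0]hex-3-en-2-one
Product: 10 (1S,4R,5R)-4-methyl-4-(prop-2-en-1-yl)bicyclo[3.1.0]hexan-2-one, via silyl enol ether 9 (not isolated)
Conditions: CH2=CHCH2MgBr, CuBr·SMe2 (1.1 equiv each), Me3SiCl, THF, −78 °C; then K2CO3 (cat.), MeOH, 0 °C
Reagents that add atoms: allylmagnesium bromide, C=CC[Mg]Br; chlorotrimethylsilane, C[Si](C)(C)Cl (silicon is carried by 9 only)
Why: Allylcopper with Me3SiCl activation adds 1,4 even to β,β-disubstituted enones. The allyl group enters anti to the cyclopropane, so the methyl group is pushed to the cyclopropane face and the quaternary C10 is set by relay from step 2; methanolysis frees the ketone from 9.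

Step 6
Reactants: 10 (1S,4R,5R)-4-methyl-4-(prop-2-en-1-yl)bicyclo[3.1.0]hexan-2-one
Product: 11 (1S,4R,5R)-4-methyl-4-(2-oxoethyl)bicyclo[3.1.0]hexan-2-one
Conditions: O3, CH2Cl2–MeOH, −78 °C; then Me2S, −78 °C → rt
Reagents that add atoms: ozone, [O-][O+]=O
Why: Ozonolysis with reductive work-up cleaves the only alkene; the ketone and the cyclopropane are inert to ozone at −78 °C.

Step 7
Reactants: 11 (1S,4R,5R)-4-methyl-4-(2-oxoethyl)bicyclo[3.1.0]hexan-2-one
Product: 12 (1S,4R,5R)-4-[(2R)-2-hydroxypent-4-en-1-yl]-4-methylbicyclo[3.1.0]hexan-2-one
Conditions: CH2=CHCH2SnBu3, (R)-BINOL (20 mol %), Ti(OiPr)4 (10 mol %), 4 Å molecular sieves, CH2Cl2, −20 °C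
Reagents that add atoms: allyltributylstannane, C=CC[Sn](CCCC)(CCCC)CCCC
Why: Keck allylation; the BINOL–titanium Lewis acid activates only the aldehyde (the hindered ketone should not react at −20 °C) and the stannane attacks its Re face to give the (R)-carbinol. This temporary stereocentre is chosen so that the hydroxyl lies on the α face of ring B in 16.

Step 8
Reactants: 12 (1S,4R,5R)-4-[(2R)-2-hydroxypent-4-en-1-yl]-4-methylbicyclo[3.1.0]hexan-2-one
Product: 13 (1S,4R,5R)-4-[(2R)-2-(tert-butyldimethylsilyloxy)pent-4-en-1-yl]-4-methylbicyclo[3.1.0]hexan-2-one
Conditions: tBuMe2SiCl, imidazole, DMF, rt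
Reagents that add atoms: tert-butyldimethylsilyl chloride, CC(C)(C)[Si](C)(C)Cl
Why: Standard silylation of the secondary alcohol; it prevents six-membered oxa-Michael addition of the hydroxyl to the α-methylene ketone made in step 9.

Step 9
Reactants: 13 (1S,4R,5R)-4-[(2R)-2-(tert-butyldimethylsilyloxy)pent-4-en-1-yl]-4-methylbicyclo[3.1.0]hexan-2-one
Product: 14 (1S,4S,5R)-4-[(2R)-2-(tert-butyldimethylsilyloxy)pent-4-en-1-yl]-4-methyl-3-methylidenebicyclo[3.1.0]hexan-2-one
Conditions: (CH2O)n, iPr2NH·CF3CO2H, THF, reflux
Reagents that add atoms: formaldehyde (as paraformaldehyde), C=O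
Why: Direct α-methylenation (Mannich condensation and β-elimination of the amine) can take place only at C3 of the bicycle, the sole enolisable position; the quaternary neighbour retards dimerisation of the α-methylene ketone.

Step 10
Reactants: 14 (1S,4S,5R)-4-[(2R)-2-(tert-butyldimethylsilyloxy)pent-4-en-1-yl]-4-methyl-3-methylidenebicyclo[3.1.0]hexan-2-one
Product: 16 8α-hydroxy-11,12,13,15-tetranorlinden-5-en-4-one, via silyl ether 15 (not isolated)
Conditions: second-generation Grubbs catalyst RuCl2(=CHPh)(PCy3)(1,3-dimesitylimidazolidin-2-ylidene) (5 mol %), CH2Cl2, 40 °C; then HF·pyridine, THF, 0 °C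
Reagents that add atoms: none
Why: Ring-closing metathesis; the ruthenium carbene forms at the terminal alkene and closes onto the 1,1-disubstituted enone alkene, giving six-membered ring B with the C5=C6 bond and releasing ethene. Fluoride then removes the silyl group, and the free alcohol can no longer add to the now endocyclic enone.

Step 11
Reactants: 16 8α-hydroxy-11,12,13,15-tetranorlinden-5-en-4-one
Product: 17 8α-hydroxy-11,12,13,15-tetranor-5αH-lindenan-4-one
Conditions: H2 (1 atm), [Ir(cod)(PCy3)(py)]PF6 (10 mol %), CH2Cl2, rt
Reagents that add atoms: none
Why: Hydroxyl-directed homogeneous hydrogenation; the cationic iridium centre binds the 8α-hydroxyl and the alkene and adds both hydrogens syn to the α face, the β face being closed by the axial C14 methyl and the cyclopropane, which sets C5 (H α) and the trans ring fusion. A homogeneous catalyst is chosen so that C5–H comes from the metal and not from ketonisation of an enol.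

Step 12
Reactants: 17 8α-hydroxy-11,12,13,15-tetranor-5αH-lindenan-4-one
Product: 18 11,12,13-trinor-5αH-linden-4(15)-en-8α-ol
Conditions: Zn, CH2Br2, TiCl4 (reagent pre-formed in THF), CH2Cl2, 0 °C → rt
Reagents that add atoms: dibromomethane, BrCBr
Why: Takai–Lombardo methylenation uses a non-basic gem-dimetallic reagent, so the C5 stereocentre next to the ketone is not epimerised (a basic Wittig ylide could equilibrate it towards the cis-fused ketone); the free hydroxyl is tolerated.

Step 13
Reactants: 18 11,12,13-trinor-5αH-linden-4(15)-en-8α-ol
Product: 19 11,12,13-trinor-5αH-linden-4(15)-en-8-one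
Conditions: Dess–Martin periodinane, pyridine, CH2Cl2, 0 °C → rt
Reagents that add atoms: none
Why: Buffered Dess–Martin oxidation converts the secondary alcohol to the ketone without acid that could isomerise the vinylcyclopropane.

Step 14
Reactants: 19 11,12,13-trinor-5αH-linden-4(15)-en-8-one; 20 ethyl pyruvate
Product: 21 ethyl 11-hydroxy-8-oxo-5αH-linden-4(15)-en-12-oate (mixture of C7 and C11 epimers)
Conditions: LiN(iPr)2, THF, −78 °C; then 20, −78 °C; aq NH4Cl
Reagents that add atoms: none
Why: Kinetic deprotonation occurs at C7 (C9 is neopentylic, next to quaternary C10) and the enolate adds to the ketone carbonyl of the pyruvate in a crossed aldol reaction; the two new stereocentres are removed in step 15.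

Step 15
Reactants: 21 ethyl 11-hydroxy-8-oxo-5αH-linden-4(15)-en-12-oate
Product: 22 5αH-lindena-4(15),7(11),8-trien-12,8-olide (chloranthalactone A)
Conditions: p-TsOH·H2O (20 mol %), toluene, 80 °C
Reagents that add atoms: none
Why: Acid-catalysed dehydration to the alkylidene keto ester, enolisation of the C8 ketone towards C9 and lactonisation with loss of ethanol give the α-methyl-γ-alkylidene butenolide, the standard ketone-to-butenolide annulation; the temperature is kept at 80 °C to spare the vinylcyclopropane.

Step 16
Reactants: 22 5αH-lindena-4(15),7(11),8-trien-12,8-olide (two molecules)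
Product: 23 CNP0265879.1, the head-to-head [2+2] dimer of 22 through C8–C8' and C9–C9'
Conditions: hν (medium-pressure Hg lamp, Pyrex filter, λ > 300 nm), degassed hexane–CH2Cl2, rt
Reagents that add atoms: none
Why: [2+2] Photocycloaddition of the γ-alkylidene butenolide chromophore; bonding between the two C9 termini gives the most stabilised 1,4-diradical (both radicals at C8, allylic and oxygen-substituted), which closes C8–C8' to the head-to-head dimer. Each monomer reacts on its α face, opposite the axial C14 methyl on C10, and the halves take the anti arrangement, so C8, C9, C8' and C9' are set as in the cis-anti-cis, C2-symmetric target.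

## Compound list

1 | 3-methylcyclopent-2-en-1-one | CC1=CC(=O)CC1 | starting material
2 | N-bromosuccinimide | O=C1CCC(=O)N1Br | starting material
3 | 3-(bromomethyl)cyclopent-2-en-1-one | O=C1C=C(CBr)CC1 | intermediate
4 | (1S,5R)-bicyclo[3.1.0]hexan-2-one | O=C1CC[C@@H]2C[C@H]12 | intermediate
5 | 2-(trimethylsilyloxy)bicyclo[3.1.0]hex-2-ene, ring stereocentres as in 4 | C[Si](C)(C)OC1=CC[C@@H]2C[C@H]12 | intermediate (not isolated)
6 | (1S,5S)-bicyclo[3.1.0]hex-3-en-2-one | O=C1C=C[C@@H]2C[C@H]12 | intermediate
7 | 4-methyl-2-(trimethylsilyloxy)bicyclo[3.1.0]hex-2-ene, methyl anti to the cyclopropane | C[Si](C)(C)OC1=C[C@@H](C)[C@@H]2C[C@H]12 | intermediate (not isolated)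
8 | (1S,5R)-4-methylbicyclo[3.1.0]hex-3-en-2-one | O=C1C=C(C)[C@@H]2C[C@H]12 | intermediate
9 | 4-methyl-4-(prop-2-en-1-yl)-2-(trimethylsilyloxy)bicyclo[3.1.0]hex-2-ene, allyl anti to the cyclopropane | C[Si](C)(C)OC1=C[C@@](C)(CC=C)[C@@H]2C[C@H]12 | intermediate (not isolated)
10 | (1S,4R,5R)-4-methyl-4-(prop-2-en-1-yl)bicyclo[3.1.0]hexan-2-one | O=C1C[C@@](C)(CC=C)[C@@H]2C[C@H]12 | intermediate
11 | (1S,4R,5R)-4-methyl-4-(2-oxoethyl)bicyclo[3.1.0]hexan-2-one | O=C1C[C@@](C)(CC=O)[C@@H]2C[C@H]12 | intermediate
12 | (1S,4R,5R)-4-[(2R)-2-hydroxypent-4-en-1-yl]-4-methylbicyclo[3.1.0]hexan-2-one | O=C1C[C@@](C)(C[C@H](O)CC=C)[C@@H]2C[C@H]12 | intermediate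
13 | (1S,4R,5R)-4-[(2R)-2-(tert-butyldimethylsilyloxy)pent-4-en-1-yl]-4-methylbicyclo[3.1.0]hexan-2-one | O=C1C[C@@](C)(C[C@H](O[Si](C)(C)C(C)(C)C)CC=C)[C@@H]2C[C@H]12 | intermediate
14 | (1S,4S,5R)-4-[(2R)-2-(tert-butyldimethylsilyloxy)pent-4-en-1-yl]-4-methyl-3-methylidenebicyclo[3.1.0]hexan-2-one | O=C1C(=C)[C@@](C)(C[C@H](O[Si](C)(C)C(C)(C)C)CC=C)[C@@H]2C[C@H]12 | intermediate
15 | 8α-(tert-butyldimethylsilyloxy)-11,12,13,15-tetranorlinden-5-en-4-one (C4 ketone, C5=C6, 10β-methyl, β-cyclopropane) | O=C1[C@H]2C[C@H]2[C@@]2(C)C1=CC[C@@H](O[Si](C)(C)C(C)(C)C)C2 | intermediate (not isolated)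
16 | 8α-hydroxy-11,12,13,15-tetranorlinden-5-en-4-one | O=C1[C@H]2C[C@H]2[C@@]2(C)C1=CC[C@@H](O)C2 | intermediate
17 | 8α-hydroxy-11,12,13,15-tetranor-5αH-lindenan-4-one (trans-fused rings A and B) | O=C1[C@H]2C[C@H]2[C@@]2(C)[C@H]1CC[C@@H](O)C2 | intermediate
18 | 11,12,13-trinor-5αH-linden-4(15)-en-8α-ol | C=C1[C@H]2C[C@H]2[C@@]2(C)[C@H]1CC[C@@H](O)C2 | intermediate
19 | 11,12,13-trinor-5αH-linden-4(15)-en-8-one | C=C1[C@H]2C[C@H]2[C@@]2(C)[C@H]1CCC(=O)C2 | intermediate
20 | ethyl pyruvate (ethyl 2-oxopropanoate) | CCOC(=O)C(C)=O | starting material
21 | ethyl 11-hydroxy-8-oxo-5αH-linden-4(15)-en-12-oate (C7 and C11 epimers) | C=C1[C@H]2C[C@H]2[C@@]2(C)[C@H]1CC(C(C)(O)C(=O)OCC)C(=O)C2 | intermediate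
22 | 5αH-lindena-4(15),7(11),8-trien-12,8-olide (chloranthalactone A) | C=C1[C@H]2C[C@H]2[C@@]2(C)[C@H]1CC1=C(C)C(=O)OC1=C2 | intermediate
23 | CNP0265879.1, head-to-head cis-anti-cis [2+2] dimer of 22 (C8–C8' and C9–C9') | C=C1[C@H]2C[C@H]2[C@@]2(C)[C@H]1CC1=C(C)C(=O)O[C@]13[C@H]2[C@H]1[C@@]2(C)[C@@H]4C[C@@H]4C(=C)[C@@H]2CC2=C(C)C(=O)O[C@@]213 | target

## Step count and least certain steps

Total step count: 16. Longest linear sequence: 16 steps (1 to 23; 2 and 20 are purchased).

Step 2 (key step).
- What may go wrong: protonation of the enolate before it cyclises (plain reduction), hydride delivery to the wrong enantioface, and loss of substrate by hydrolysis of the allylic bromide or by alkylation of the protein. The ring enone lies outside the reported substrate range.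
- Fallback, from 3 back to 4: asymmetric copper hydride conjugate reduction of 3 (Cu(OAc)2, a chiral bisphosphine such as DTBM-SEGPHOS in the enantiomer that gives the S ketone, polymethylhydrosiloxane, toluene, 0 °C; fluoride work-up) should give (S)-3-(bromomethyl)cyclopentan-1-one F1. Its enolate (KOtBu, THF, 0 °C) closes the same C2–C3 bond by 3-exo-tet alkylation and rejoins the route at 4; the chiral hydride donor changes from enzyme to metal catalyst and the cyclisation becomes a separate operation.

Step 5.
- What may go wrong: competing 1,2-addition of the allyl reagent and slow addition at the hindered β-carbon.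
- Fallback, from 8 back to 10: deliberate 1,2-addition of CH2=CHCH2MgBr (THF, −78 °C) from the α face gives 2-allyl-4-methylbicyclo[3.1.0]hex-3-en-2-ol F2. Anionic oxy-Cope rearrangement (KH, 18-crown-6, THF, rt) then carries the allyl group suprafacially to C10 and gives 10 after protonation.

Step 11.
- What may go wrong: insufficient facial selectivity (related hydrindenones tend to hydrogenate to the cis-fused isomer) and epimerisation at C5 through an enol.
- Fallback, from 15 (kept by omitting the fluoride treatment of step 10) back to 18, so that step 12 is not needed; a palladium hydride sets the ring fusion instead. 15 is hydrogenated without regard to selectivity (H2, Pd/C, EtOAc) to the C5-epimeric 8α-(tert-butyldimethylsilyloxy)-11,12,13,15-tetranorlindenan-4-ones F3. KN(SiMe3)2 and PhNTf2 give the C4(5)-enol triflate F4, which erases C5. Stille coupling with Bu3SnCH2OH (Pd(PPh3)4, zerovalent palladium, LiCl, dioxane) gives the 15-hydroxy-4(5)-ene F5, and formic acetic anhydride with pyridine gives its formate F6. Pd(OAc)2 and PBu3 in dioxane at 100 °C ionise F6, CO2 is lost, and hydride is delivered to C5 from the less hindered α face with formation of the exocyclic C4=C15 bond (formate reduction of allylic esters to exo-methylene compounds), giving the 8α-silyl ether of 18, F7. HF·pyridine then returns to the route at 18.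

Step 15.
- What may go wrong: acid-induced migration of the exocyclic double bond or opening of the vinylcyclopropane, and incomplete lactonisation.
- Fallback, from 21 back to 22, without strong acid: dehydration of 21 (MsCl, Et3N, then DBU, CH2Cl2) gives ethyl 8-oxo-5αH-lindena-4(15),7(11)-dien-12-oate F8. Saponification (LiOH, THF–H2O, then mild acidification) gives the ring-closed pseudo-acid 8-hydroxy-5αH-lindena-4(15),7(11)-dien-12,8-olide F9, and Ac2O with NaOAc dehydrates F9 to 22.

Step 16.
- What may go wrong: formation of head-to-tail or syn dimers, cycloaddition at the C7=C11 bond, and photochemical cycloreversion.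
- Fallback, from 22 back to 23, stepwise. Reductive coupling of 22 at C9 (SmI2, THF–MeOH, −78 °C), on the α face of each half, gives the C9–C9' linked bis-butenolide F10. Double γ-deprotonation and silylation (LiN(iPr)2, Me3SiCl, THF, −78 °C) gives the bis(2-trimethylsilyloxyfuran) F11. Intramolecular oxidative coupling of the two silyloxyfuran termini (Cu(OTf)2, MeCN, 0 °C) closes C8–C8' and gives 23.

## Further compounds

F1 | step 2 | (S)-3-(bromomethyl)cyclopentan-1-one | O=C1CC[C@H](CBr)C1
F2 | step 5 | 2-allyl-4-methylbicyclo[3.1.0]hex-3-en-2-ol, allyl anti to the cyclopropane | O[C@@]1(CC=C)[C@H]2C[C@H]2C(C)=C1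
F3 | step 11 | 8α-(tert-butyldimethylsilyloxy)-11,12,13,15-tetranorlindenan-4-one, C5 epimers | O=C1[C@H]2C[C@H]2[C@@]2(C)C1CC[C@@H](O[Si](C)(C)C(C)(C)C)C2
F4 | step 11 | C4(5)-enol triflate of F3 | FC(F)(F)S(=O)(=O)OC=1[C@H]2C[C@H]2[C@@]2(C)C=1CC[C@@H](O[Si](C)(C)C(C)(C)C)C2
F5 | step 11 | 8α-(tert-butyldimethylsilyloxy)-11,12,13-trinorlinden-4(5)-en-15-ol | OCC=1[C@H]2C[C@H]2[C@@]2(C)C=1CC[C@@H](O[Si](C)(C)C(C)(C)C)C2
F6 | step 11 | formate of F5 | O=COCC=1[C@H]2C[C@H]2[C@@]2(C)C=1CC[C@@H](O[Si](C)(C)C(C)(C)C)C2
F7 | step 11 | 8α-tert-butyldimethylsilyl ether of 18 | C=C1[C@H]2C[C@H]2[C@@]2(C)[C@H]1CC[C@@H](O[Si](C)(C)C(C)(C)C)C2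
F8 | step 15 | ethyl 8-oxo-5αH-lindena-4(15),7(11)-dien-12-oate | C=C1[C@H]2C[C@H]2[C@@]2(C)[C@H]1CC(=C(C)C(=O)OCC)C(=O)C2
F9 | step 15 | 8-hydroxy-5αH-lindena-4(15),7(11)-dien-12,8-olide | C=C1[C@H]2C[C@H]2[C@@]2(C)[C@H]1CC1=C(C)C(=O)OC1(O)C2
F10 | step 16 | C9–C9' linked bis-butenolide (hydrogen at C8 and C8', epimers) | C=C1[C@H]2C[C@H]2[C@@]2(C)[C@H]1CC1=C(C)C(=O)OC1[C@H]2[C@H]1[C@@]2(C)[C@@H]4C[C@@H]4C(=C)[C@@H]2CC2=C(C)C(=O)OC21
F11 | step 16 | C9–C9' linked bis(2-trimethylsilyloxyfuran) | C=C1[C@H]2C[C@H]2[C@@]2(C)[C@H]1Cc1c(C)c(O[Si](C)(C)C)oc1[C@H]2[C@H]1[C@@]2(C)[C@@H]4C[C@@H]4C(=C)[C@@H]2Cc2c(C)c(O[Si](C)(C)C)oc21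
A1 | alternative 1 | C4,C4'-diketone of the dimer with both cyclopropanes in place | O=C1[C@H]2C[C@H]2[C@@]2(C)[C@H]1CC1=C(C)C(=O)O[C@]13[C@H]2[C@H]1[C@@]2(C)[C@@H]4C[C@@H]4C(=O)[C@@H]2CC2=C(C)C(=O)O[C@@]213
A2 | alternative 1 | bis(α-diazoketone) of the 6-4-6 bis-butenolide core (C10 and C10' methyl and vinyl) | C=C[C@@]2(C)[C@H](C(=O)C=[N+]=[N-])CC1=C(C)C(=O)O[C@]13[C@H]2[C@H]1[C@@](C)(C=C)[C@H](C(=O)C=[N+]=[N-])CC2=C(C)C(=O)O[C@@]213
A3 | alternative 2 | 3-allylbicyclo[3.1.0]hex-3-en-2-one | C=CCC1=C[C@@H]2C[C@@H]2C1=O
A4 | alternative 2 | pent-1-en-4-yne | C=CCC#C
A5 | alternative 2 | cyclopropene | C1=CC1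
A6 | alternative 3 | cyclopropyl carbinol with the ring A stereocentres in place | O[C@H]1[C@H]2C[C@H]2[C@@]2(C)[C@H]1CC1(OCCO1)CC2
A7 | alternative 3 | trans-hydrindenol (4β-hydroxy, C1=C3 alkene, C7 dioxolane) | O[C@H]1C=C[C@@]2(C)[C@H]1CC1(OCCO1)CC2
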